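The numbers in the tables stem from a simulated flask for an exercise.

If a single step, first order in substrate and in free catalyst, had run these flasks, then a flask with both cut by half would have converted half the fraction of its charge in a given time while conversion stayed small, so I began by testing that.

| flask | substrate | reagent | free catalyst | remark |
|---|---|---|---|---|
| summer | 0.20 M | 0.55 equiv | 5 mol% | run made earlier |
| dawn | 0.20 M | 2.2 equiv | 5 mol% | run made earlier |
| autumn | 0.10 M | 1.1 equiv | 5 mol% | run made earlier |
| flask | 0.20 M | 1.10 equiv | 5 mol% |  |

| run | time / h | target / % | substrate / % |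
|---|---|---|---|
| summer | 1.50 | 1 | 96 |
| summer | 2.50 | 2 | 92 |
| summer | 4.00 | 6 | 88 |
| summer | 8.00 | 14 | 82 |
| summer | 12.0 | 23 | 71 |
| summer | 20.0 | 33 | 64 |
| dawn | 1.33 | 0 | 96 |
| dawn | 4.00 | 8 | 91 |
| dawn | 8.00 | 17 | 76 |
| dawn | 10.0 | 23 | 76 |
| dawn | 15.0 | 29 | 63 |
| dawn | 20.0 | 43 | 55 |
| autumn | 4.00 | 9 | 92 |
| autumn | 8.00 | 17 | 83 |
| autumn | 12.0 | 23 | 73 |
| autumn | 15.0 | 32 | 66 |
| autumn | 20.0 | 43 | 60 |

(each reading ± 2 percentage points)

- apparent order in free catalyst when 30% of the substrate are converted (percent change of the rate of making target for one percent more free catalyst charged)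
- factor on the rate of making target when 30% of the substrate are converted if reagent is charged twice over



The summer and autumn runs were charged the same molar reagent, 0.110 M and 0.110 M, while autumn had 0.10 M of substrate against 0.20 M with the same loading, and at 12.0 h they had made 23% and 23% of their charges, each reading with a scatter of 2 percentage points. That read as 1.00 for the percent change of the rate per percent more substrate and free catalyst together at equal reagent charge, the dilution budget, which is less than the 2 that the single step asks for.

Next I added the reagent: at 8.00 h the dawn run with 2.2 equiv had made 17% and the summer run with 0.55 equiv had made 14%, which reads as a reagent order of 0.140, a loose reading given the scatter, so I reckoned 1.10 for doubling the charge in the new flask.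

Then I divided the budget. In the dawn run the rate over the second 10.0 h stood at 0.870 of the rate over the first, while the mean substrate fraction went from 0.880 to 0.655, which reads as a substrate order of 0.473, a loose reading given the scatter. That left 0.527 as my order in free catalyst.

The forecast gave 0.9 (0.65 to 1.1) for that order, higher than mine, and 1.1 (1 to 1.35) for the doubling, holding that “the order in substrate looks near zero”.

The flask gave an order of 0.64 in free catalyst and a factor of 1.11.

    2 catalyst intermediate C ⇌ resting dimer, settled at all times (K = 3800 M⁻¹)
    catalyst intermediate C ⇌ free catalyst + target (K = 0.460 M, k = 4.97 h⁻¹)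
    catalyst intermediate A → catalyst intermediate B (k = 48.4 h⁻¹)
    reagent + free catalyst → catalyst intermediate A (k = 23.2 M⁻¹ h⁻¹)
    substrate + catalyst intermediate B ⇌ catalyst intermediate C (K = 147 M⁻¹, k = 13.6 M⁻¹ h⁻¹)

At 10.0 h this flask held 60.6% of its catalyst in the resting dimer, its resting state, against 10.1% as free catalyst. Taking 0.64 from the budget left 0.358 for substrate, and with that order I reckoned the rate of the second stretch of the dawn run at 0.900 of the first, where the readings gave 0.870.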